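## Structural features

Compound 31 is an elemane-type sesquiterpenoid: a cyclohexane with all six ring carbons substituted, cis-fused across C7–C8 to an α-methylene-γ-butyrolactone (C11=C13, carbonyl C12, ring oxygen on C8). The ring carbons are numbered C5 (bearing the C4 propenyl unit with methylene C3 and acetoxymethyl C15), C6 (isobutyrate), C7, C8, C9 (acetate) and C10 (methyl C14, vinyl C1–C2). All six are stereocentres in one unbroken row. The C5 substituent, the C6 oxygen, the C7 lactone carbon, the C8 oxygen and the C10 methyl lie on one face (β); only the C9 acetate and the C10 vinyl group lie on the other (α). The fragile parts are the methylene lactone (Michael acceptor, base-sensitive), the allylic acetate, and three esters of which the isobutyrate must go selectively onto the most hindered hydroxyl. The real difficulty lies in the quaternary C10 between C5 and C9, and in the all-cis C5/C6/C7 array, whose C5/C6 relationship is the one that Felkin–Anh addition of hydride, not of a carbon nucleophile, delivers. The key step exploits the fact that C10 carries a vinyl group and the ring carbon C9: if C8–C9 is cut as an alkene, C9 becomes a second vinyl group and C10 is a non-stereogenic methyl divinyl carbon. C10 then becomes stereogenic only when ring-closing metathesis draws one vinyl group into the ring, and the C8=C9 alkene so formed sits exactly where the trans C8–O/C9–O pair is needed.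

## Logic of the disconnections

31 ⇒ 30 ⇒ 29 ⇒ 28. The acyl C–O bonds are cut first: isobutyryl at O6, then both acetyls at O9 and O15. Acyl groups would not survive the enolate chemistry used earlier, so they go on last, and 28 carries only a silyl ether and free hydroxyls. The forward demand is differentiation of three oxygens, met by the order of unveiling: in 28 the C9 and C15 hydroxyls are free together while O6 is still silylated.

28 ⇒ 26 ⇒ 25. The lactone C8–O bond and the C9–O bond are traced back to one epoxide oxygen and then to the C8=C9 alkene. A β oxygen on C8 trans to an α oxygen on C9 is what anti opening of an α-epoxide by the C12 ester carbonyl gives, and the tether allows only the cis ring fusion. Two stereocentres and the lactone thus come from one alkene. The forward step must epoxidise 25 on the α face and only at the ring alkene.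

25 ⇒ 21. The C11=C13 bond is cut. In 21 there is one carbonyl group and no free hydroxyl, so a single enolate forms; later, with acetates present, a strong base could not be used. The forward step must leave the allylic C7–H alone.

21 ⇒ 20. The C8=C9 bond is cut to two vinyl groups. This removes the ring and the C10 stereocentre at once, since C10 in 20 bears two identical vinyl groups. The forward step must choose between two diastereotopic vinyl groups and must not engage the C3=C4 alkene.

20 ⇒ 19 ⇒ 18. The C8=CH2 bond is cut to an aldehyde and the aldehyde is traced to a methyl ester. This puts C8 at the carboxyl level, which is what the enolate chemistry at C7 needs. The forward steps must tell the methyl ester from the tert-butyl ester and keep C7 from epimerising.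

18 ⇒ 17 ⇒ 14 + 15. After the O6–Si bond, the C7–C11 bond is cut. Alkylating the dianion of 14 places C11 anti to O6, which is the C6/C7 relationship of the target, and brings in C11–C12 already as the tert-butyl ester. The forward step needs C-alkylation of a hindered dianion by an α-bromo ester.

14 ⇒ 13 ⇒ 9 + 10. The C6–H bond is cut, then C6–C7. Adding a C7 nucleophile to a C6 aldehyde would be expected to enter anti to C10 and give the C6 epimer, so C6–C7 is made at the ketone level and the hydride is delivered last. Felkin–Anh attack of hydride anti to C10 then gives the required C5/C6 relationship. The forward steps need C-acylation by a very hindered acyl group and no epimerisation at C5.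

9 ⇒ 7. The C5–C10 bond is cut as a [3,3] rearrangement of an ester enolate. The allyl terminus of 7 ends as a carbon with two identical vinyl groups, so only C5 is stereogenic and the quaternary carbon needs no stereocontrol. The forward step must differentiate the enolate faces by a chiral controller on the enolate oxygen.

7 ⇒ 6 + 2, 6 ⇒ 5 ⇒ 4 ⇒ 3, 2 ⇒ 1. The ester C–O bond is cut, then the O15–Si bond, and the C15 alcohol is traced to the conjugated carboxyl group of 3; the second vinyl group of 2 is traced to the alkyne of 1. All three ends (1, 3, 10) and 15 are commercial. The forward steps need acid-over-ester selectivity, and the C3=C4 alkene must stay out of conjugation.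

## Other disconnections considered

Alternative 1: The cut is at C5–C4 and C10–C1 on a preformed ring, enone A2 (4,4-dimethoxy-2-methylcyclohex-2-en-1-one). In the forward step a copper-catalysed asymmetric conjugate addition of an isopropenylmagnesium halide at C5 is followed by Michael trapping of the C10 enolate with a vinyl sulfoxide. This gives A1 with the sulfinylethyl arm (a latent vinyl group) trans to the propenyl group.
- In its favour: the ring is bought; C10 is fixed by a C–C bond formed anti to the new C5 substituent, a dependable substrate rule; the C9 ketone and the masked C6 ketone are in place.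
- Against it here: conjugate addition to an α-methyl enone next to a ketal carbon is slow; a fully substituted enolate adds poorly to a weak acceptor; the propenyl group arrives without the C15 oxygen, so an allylic oxidation beside other alkenes is needed later; C7 and C8 are bare methylenes that still need the C11–C12 chain, the C8 oxygen and four stereocentres.
- Comparison: at C10 this plan is the better one, since it does not depend on a catalyst distinguishing two vinyl groups, and it needs no ring closure. In mechanism both set C5 by enolate-type chemistry and are equal there. In step economy the chosen plan is ahead, because 20 already holds every carbon and the C5, C6, C7 centres before the ring closes.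

Alternative 2: The cut is at C7–C8 and the lactone O–C12 bond of A3, leading to the open-chain aldehyde A4, which carries a Z 2-(bromomethyl)enoate. In the forward step indium metal makes an allylindium whose γ-carbon C7 adds to the C8 aldehyde, and the C8 alkoxide closes the lactone.
- In its favour: carbocycle, lactone and exocyclic methylene form in one operation; no strong base and no epoxide are needed late; the three oxygens arrive already differentiated (PMB, silyl, acetate), so A3 is about four simple steps from 31.
- Against it here: A4 must hold C5, C6, C9 and a stereogenic quaternary C10 in an open chain, so C10 needs a stereoselective quaternary C–C bond formation; the α-alkoxy aldehyde is epimerisable; the sense of attack at C7/C8 relative to four existing centres is hard to foresee.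
- Comparison: in the endgame this plan is the better one on step and redox economy, and it is the equal of the chosen plan in closing a six-membered ring from an acyclic chain. It is weaker in the supply of its precursor, which is longer and stereochemically more demanding than 20.

Alternative 3: The cut is at C5–C6 and C9–C10: diene A6 (C6 to C9, silyloxy on C6) and the E keto enoate A7 (C5 and C10) combine in a chiral-Lewis-acid-catalysed endo Diels–Alder reaction to give A5.
- In its favour: two C–C bonds, the ring and three stereocentres including quaternary C10 come in one catalytic step from two small achiral partners; ortho and endo rules place the silyloxy group cis to the acetyl group; the E geometry fixes methyl cis to the C5 substituent stereospecifically.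
- Against it here: the ester must be turned into the vinyl group and the acetyl group into the oxygenated propenyl unit; the C7=C8 alkene and the C9 methylene must then receive a carbon substituent at C7 and oxygens at C8 and C9 with three new stereocentres; the dienophile has two different carbonyl groups competing for the Lewis acid.
- Comparison: for the C5/C6/C10 triad this plan is the better one (one step against rearrangement, reduction and metathesis), and it is equal in giving a cyclohexene that must be oxidised further. The alkene of 21 lies where both oxygens go and C7 already bears the chain that delivers the lactone oxygen, so the chosen plan is ahead in step economy after the ring is made.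

Key step: step 13

Remarks: TBS = tert-butyldimethylsilyl (TBSO = its ether); β is the ring face of the C10 methyl group.
Assumption: the (4S,5S) boron controller in step 6 is taken as the matched antipode; if the sense of induction is the opposite, the mirror-image reagent is used with no other change. The enantiomer of the aryloxide in step 13 is chosen so that 21 is formed.

## Steps

Step 1
Reactants: 1 (2E)-3-methylpent-2-en-4-yn-1-ol
Product: 2 (2E)-3-methylpenta-2,4-dien-1-ol
Conditions: H2 (1 atm), Pd/CaCO3 poisoned with Pb(OAc)2, quinoline, EtOAc, 0 °C, stopped after 1 equiv H2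
Reagents that add atoms: none
Why: Partial hydrogenation of a terminal alkyne on poisoned palladium should stop at the vinyl group; the trisubstituted E alkene is untouched and keeps its geometry.

Step 2
Reactants: 3 4-methyl hydrogen itaconate (4-methoxy-2-methylidene-4-oxobutanoic acid)
Product: 4 methyl 3-(hydroxymethyl)but-3-enoate
Conditions: BH3·THF (1.0 equiv), THF, −10 → 20 °C; H2O
Reagents that add atoms: none
Why: Borane reduction of a carboxylic acid through its acyloxyborane is much faster than reduction of the methyl ester. The alkene is electron-poor while conjugated to the acyloxyborane, so with one equivalent of borane hydroboration should not compete.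

Step 3
Reactants: 4 methyl 3-(hydroxymethyl)but-3-enoate
Product: 5 methyl 3-(TBSO-methyl)but-3-enoate
Conditions: TBSCl, imidazole, CH2Cl2, 0 → 23 °C
Reagents that add atoms: tert-butyldimethylsilyl chloride, CC(C)(C)[Si](C)(C)Cl
Why: Silyl ether formation at a primary alcohol; done at once so that 4 cannot lactonise.

Step 4
Reactants: 5 methyl 3-(TBSO-methyl)but-3-enoate
Product: 6 3-(TBSO-methyl)but-3-enoic acid
Conditions: LiOH, THF/H2O 3:1, 0 °C; 0.5 M HCl to pH 4 at 0 °C
Reagents that add atoms: lithium hydroxide (hydroxide oxygen of the new carboxyl group), [Li+].[OH-]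
Why: Saponification of an unhindered methyl ester; once the carboxylate has formed, α-deprotonation is disfavoured, so the alkene should stay out of conjugation.

Step 5
Reactants: 6 3-(TBSO-methyl)but-3-enoic acid; 2 (2E)-3-methylpenta-2,4-dien-1-ol
Product: 7 (2E)-3-methylpenta-2,4-dien-1-yl 3-(TBSO-methyl)but-3-enoate
Conditions: N,N'-diisopropylcarbodiimide, DMAP (5 mol%), CH2Cl2, −20 → 0 °C
Reagents that add atoms: none
Why: Steglich esterification of a primary allylic alcohol; low temperature and little DMAP limit ketene formation and migration of the β,γ-alkene into conjugation.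

Step 6
Reactants: 7 (2E)-3-methylpenta-2,4-dien-1-yl 3-(TBSO-methyl)but-3-enoate
Product: 9 (2R)-2-[3-(TBSO)prop-1-en-2-yl]-3-ethenyl-3-methylpent-4-enoic acid, via O-boron ketene acetal 8 (not isolated)
Conditions: (4S,5S)-2-bromo-4,5-diphenyl-1,3-bis{[3,5-bis(trifluoromethyl)phenyl]sulfonyl}-1,3,2-diazaborolidine (1.2 equiv), iPr2NEt, CH2Cl2, −78 °C; then −20 → 4 °C; aqueous work-up
Reagents that add atoms: none
Why: Enantioselective Ireland–Claisen rearrangement of a boron ester enolate through a chair transition state; soft enolisation is easy because the α-CH2 is also allylic. Only C5 becomes stereogenic, since the allyl terminus ends with two identical vinyl groups. Its configuration is set by the C2-symmetric sulfonamide ligands on boron, which shield one enolate face.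

Step 7
Reactants: 9 (2R)-2-[3-(TBSO)prop-1-en-2-yl]-3-ethenyl-3-methylpent-4-enoic acid; 10 potassium methyl malonate
Product: 13 methyl (4R)-4-[3-(TBSO)prop-1-en-2-yl]-5-ethenyl-5-methyl-3-oxohept-6-enoate, via acyl imidazolide 11 (not isolated), via acylmalonic half-ester 12 (not isolated)
Conditions: carbonyldiimidazole, THF, 23 °C; then 10, MgCl2, Et3N, THF, 23 → 40 °C; 1 M HCl, 0 °C
Reagents that add atoms: none
Why: Masamune–Brooks C-acylation of a magnesium malonate half ester by an acyl imidazolide, with decarboxylation on acidification. The conditions are near neutral and the product is held as its magnesium chelate enolised at C7, so the allylic C5–H should not be touched.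

Step 8
Reactants: 13 methyl (4R)-4-[3-(TBSO)prop-1-en-2-yl]-5-ethenyl-5-methyl-3-oxohept-6-enoate
Product: 14 methyl (3R,4R)-4-[3-(TBSO)prop-1-en-2-yl]-5-ethenyl-3-hydroxy-5-methylhept-6-enoate
Conditions: NaBH4, EtOH, −40 °C
Reagents that add atoms: none
Why: Felkin–Anh controlled hydride reduction: hydride should enter anti to the quaternary C10 group, with the C5 hydrogen next to the CH2CO2Me arm. This gives the C5/C6 relationship of the target, which is the C6 epimer of what a carbon nucleophile adding to the corresponding aldehyde would give.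

Step 9
Reactants: 14 methyl (3R,4R)-4-[3-(TBSO)prop-1-en-2-yl]-5-ethenyl-3-hydroxy-5-methylhept-6-enoate; 15 tert-butyl bromoacetate
Product: 17 4-tert-butyl 1-methyl (2S)-2-{(1S,2R)-2-[3-(TBSO)prop-1-en-2-yl]-3-ethenyl-1-hydroxy-3-methylpent-4-en-1-yl}butanedioate, via dilithium alkoxide enolate 16 (not isolated)
Conditions: LiN(iPr)2 (2.2 equiv), THF, −78 → −20 °C; then 15, DMPU, −78 → −30 °C; aq. NH4Cl
Reagents that add atoms: none
Why: Frater–Seebach alkylation: the lithium-chelated alkoxide enolate is alkylated by SN2 on the face opposite the C5 substituent of the chelate ring. This places C11 anti to the C6 hydroxyl and sets C7.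

Step 10
Reactants: 17 4-tert-butyl 1-methyl (2S)-2-{(1S,2R)-2-[3-(TBSO)prop-1-en-2-yl]-3-ethenyl-1-hydroxy-3-methylpent-4-en-1-yl}butanedioate
Product: 18 4-tert-butyl 1-methyl (2S)-2-{(1S,2R)-1-(TBSO)-2-[3-(TBSO)prop-1-en-2-yl]-3-ethenyl-3-methylpent-4-en-1-yl}butanedioate
Conditions: TBSOTf, 2,6-lutidine, CH2Cl2, −40 → 0 °C
Reagents that add atoms: tert-butyldimethylsilyl triflate, CC(C)(C)[Si](C)(C)OS(=O)(=O)C(F)(F)F
Why: Silyl triflate silylation of a hindered secondary alcohol; at low temperature with a hindered base both esters should survive.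

Step 11
Reactants: 18 4-tert-butyl 1-methyl (2S)-2-{(1S,2R)-1-(TBSO)-2-[3-(TBSO)prop-1-en-2-yl]-3-ethenyl-3-methylpent-4-en-1-yl}butanedioate
Product: 19 tert-butyl (3S,4S,5R)-4-(TBSO)-5-[3-(TBSO)prop-1-en-2-yl]-6-ethenyl-3-formyl-6-methyloct-7-enoate
Conditions: i-Bu2AlH (1.2 equiv), CH2Cl2, −78 °C; MeOH, then aq. KNa tartrate
Reagents that add atoms: none
Why: Partial reduction of a methyl ester to the aldehyde through a tetrahedral aluminate that is stable at −78 °C; the tert-butyl ester reacts much more slowly for steric reasons.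

Step 12
Reactants: 19 tert-butyl (3S,4S,5R)-4-(TBSO)-5-[3-(TBSO)prop-1-en-2-yl]-6-ethenyl-3-formyl-6-methyloct-7-enoate
Product: 20 tert-butyl (3R,4R,5R)-4-(TBSO)-5-[3-(TBSO)prop-1-en-2-yl]-3,6-diethenyl-6-methyloct-7-enoate
Conditions: Ph3PCH3Br, KN(SiMe3)2, THF, 0 °C; then 19, −78 → 0 °C
Reagents that add atoms: methyltriphenylphosphonium bromide, C[P+](c1ccccc1)(c1ccccc1)c1ccccc1.[Br-]
Why: Wittig methylenation; the non-stabilised ylide adds only to the aldehyde, and the low temperature protects the C7 centre α to it.

Step 13
Reactants: 20 tert-butyl (3R,4R,5R)-4-(TBSO)-5-[3-(TBSO)prop-1-en-2-yl]-3,6-diethenyl-6-methyloct-7-enoate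
Product: 21 tert-butyl 2-{(1R,4R,5R,6R)-6-(TBSO)-5-[3-(TBSO)prop-1-en-2-yl]-4-ethenyl-4-methylcyclohex-2-en-1-yl}acetate
Conditions: Mo(N-2,6-iPr2C6H3)(CHCMe2Ph)(2,5-Me2C4H2N)(OAr) (5 mol%), formed in situ from Mo(N-2,6-iPr2C6H3)(CHCMe2Ph)(2,5-Me2C4H2N)2 and ArOH [3,3'-dibromo-2'-(tert-butyldimethylsilyloxy)-5,5',6,6',7,7',8,8'-octahydro-1,1'-binaphthalen-2-ol, the antipode that furnishes 21], C6H6, 22 °C, N2, vented
Reagents that add atoms: none
Why: Olefin metathesis by the Chauvin mechanism: the Mo alkylidene first exchanges with the C8 vinyl group, the least hindered terminal alkene, by [2+2] cycloaddition and cycloreversion. The new Mo=C8 alkylidene then adds across one of the two C10 vinyl groups to a molybdacyclobutane, which opens to the C8=C9 alkene of 21 and Mo=CH2, and ethene leaves the vented flask. The closest known reaction type is the catalytic enantioselective desymmetrising ring-closing metathesis of trienes whose quaternary carbon bears two vinyl groups, run with monoaryloxide pyrrolide Mo complexes; here it is a selection between diastereotopic groups on a chiral substrate. The one ring closed is the cyclohexene, formed by joining the two ends of a 1,7-diene; the other closures would give a cyclopropene, a cyclobutene or a cyclopentene with a trisubstituted alkene. The single new stereocentre, C10, has no bond formed to it: its configuration is fixed by which vinyl group enters the metallacycle, and that choice is made by the chiral aryloxide and the stereogenic metal centre together with the C5, C6, C7 array. The step needs the vinyl group whose closure leaves the C10 methyl cis to the C5 substituent; methyl and vinyl are similar in size, so the substrate alone would discriminate poorly and catalyst control is relied on. It also needs chemoselectivity against the C3=C4 alkene, which its 1,1-disubstitution, the silyloxymethyl branch and the neighbouring quaternary carbon should secure. Ester and silyl ether groups are tolerated by this catalyst class, and no free OH is present.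

Step 14
Reactants: 21 tert-butyl 2-{(1R,4R,5R,6R)-6-(TBSO)-5-[3-(TBSO)prop-1-en-2-yl]-4-ethenyl-4-methylcyclohex-2-en-1-yl}acetate
Product: 25 tert-butyl 2-{(1S,4R,5R,6R)-6-(TBSO)-5-[3-(TBSO)prop-1-en-2-yl]-4-ethenyl-4-methylcyclohex-2-en-1-yl}prop-2-enoate, via lithium ester enolate 22 (not isolated), via Mannich base 23 (not isolated), via quaternary ammonium iodide 24 (not isolated)
Conditions: LiN(iPr)2, THF, −78 °C; (CH2=NMe2)I, −78 → 23 °C; then MeI, MeOH, 23 °C; then aq. NaHCO3, CH2Cl2, 23 °C
Reagents that add atoms: dimethylmethylideneammonium iodide, C=[N+](C)C.[I-]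
Why: α-Methylenation by Mannich reaction of the ester enolate with an iminium salt, N-methylation and E1cB loss of trimethylamine. Compound 21 has one carbonyl group and no acidic OH, and the mild base in the last stage should leave the doubly allylic C7–H alone.

Step 15
Reactants: 25 tert-butyl 2-{(1S,4R,5R,6R)-6-(TBSO)-5-[3-(TBSO)prop-1-en-2-yl]-4-ethenyl-4-methylcyclohex-2-en-1-yl}prop-2-enoate
Product: 26 tert-butyl 2-{(1S,2S,3S,4S,5R,6R)-4-(TBSO)-3-[3-(TBSO)prop-1-en-2-yl]-2-ethenyl-2-methyl-7-oxabicyclo[4.1.0]heptan-5-yl}prop-2-enoate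
Conditions: mCPBA (1.2 equiv), NaHCO3, CH2Cl2, 0 °C
Reagents that add atoms: 3-chloroperoxybenzoic acid, O=C(OO)c1cccc(Cl)c1
Why: Prilezhaev epoxidation: the cis-disubstituted ring alkene is the most nucleophilic, ahead of the monosubstituted vinyl group, the acrylate and the propenyl alkene deactivated by its allylic oxygen. The peracid should approach the α face, away from the C7 acrylate arm, the C6 silyloxy group and the C10 methyl.

Step 16
Reactants: 26 tert-butyl 2-{(1S,2S,3S,4S,5R,6R)-4-(TBSO)-3-[3-(TBSO)prop-1-en-2-yl]-2-ethenyl-2-methyl-7-oxabicyclo[4.1.0]heptan-5-yl}prop-2-enoate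
Product: 28 (3aR,4S,5S,6S,7S,7aS)-4-(TBSO)-6-ethenyl-7-hydroxy-5-(3-hydroxyprop-1-en-2-yl)-6-methyl-3-methylidenehexahydro-1-benzofuran-2(3H)-one, via bis-silyl hydroxy lactone 27 (not isolated)
Conditions: camphor-10-sulfonic acid (0.3 equiv), CH2Cl2, 0 → 23 °C; then MeOH, 0 °C
Reagents that add atoms: none
Why: Acid-promoted 5-exo opening of the epoxide by the ester carbonyl oxygen with inversion at C8 and loss of the tert-butyl group as isobutene; the tether allows only the cis-fused lactone and leaves the C9 hydroxyl on the α face. Methanol with the same acid then cleaves the primary allylic TBS ether, while the hindered secondary C6 ether should stay.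

Step 17
Reactants: 28 (3aR,4S,5S,6S,7S,7aS)-4-(TBSO)-6-ethenyl-7-hydroxy-5-(3-hydroxyprop-1-en-2-yl)-6-methyl-3-methylidenehexahydro-1-benzofuran-2(3H)-one
Product: 29 2-[(3aR,4S,5S,6S,7S,7aS)-7-acetoxy-4-(TBSO)-6-ethenyl-6-methyl-3-methylidene-2-oxooctahydro-1-benzofuran-5-yl]prop-2-en-1-yl acetate
Conditions: Ac2O, pyridine, DMAP (cat.), CH2Cl2, 0 → 23 °C
Reagents that add atoms: acetic anhydride, CC(=O)OC(C)=O
Why: DMAP-catalysed acetylation puts both acetates on in one operation, because C9 and C15 are the only free hydroxyls at this point.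

Step 18
Reactants: 29 2-[(3aR,4S,5S,6S,7S,7aS)-7-acetoxy-4-(TBSO)-6-ethenyl-6-methyl-3-methylidene-2-oxooctahydro-1-benzofuran-5-yl]prop-2-en-1-yl acetate
Product: 30 2-[(3aS,4S,5S,6S,7S,7aS)-7-acetoxy-6-ethenyl-4-hydroxy-6-methyl-3-methylidene-2-oxooctahydro-1-benzofuran-5-yl]prop-2-en-1-yl acetate
Conditions: HF·pyridine, pyridine, THF, 0 → 23 °C
Reagents that add atoms: none
Why: Fluoride cleavage of the silyl ether under mildly acidic conditions, which should spare the acetates and the methylene lactone (no basic fluoride, so no acyl migration or conjugate addition).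

Step 19
Reactants: 30 2-[(3aS,4S,5S,6S,7S,7aS)-7-acetoxy-6-ethenyl-4-hydroxy-6-methyl-3-methylidene-2-oxooctahydro-1-benzofuran-5-yl]prop-2-en-1-yl acetate
Product: 31 (3aS,4S,5S,6S,7S,7aS)-7-acetoxy-5-[3-(acetoxy)prop-1-en-2-yl]-6-ethenyl-6-methyl-3-methylidene-2-oxooctahydro-1-benzofuran-4-yl 2-methylpropanoate (CNP0500052.1)
Conditions: (i-PrCO)2O, DMAP, Et3N, CH2Cl2, 23 °C
Reagents that add atoms: isobutyric anhydride, CC(C)C(=O)OC(=O)C(C)C
Why: DMAP-catalysed acylation of the one remaining, hindered secondary hydroxyl with the anhydride; no stereocentre is touched.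

## Compound list

1 | (2E)-3-methylpent-2-en-4-yn-1-ol | C#C/C(C)=C/CO | starting material
2 | (2E)-3-methylpenta-2,4-dien-1-ol | C=C/C(C)=C/CO | intermediate
3 | 4-methyl hydrogen itaconate (4-methoxy-2-methylidene-4-oxobutanoic acid) | C=C(CC(=O)OC)C(=O)O | starting material
4 | methyl 3-(hydroxymethyl)but-3-enoate | C=C(CO)CC(=O)OC | intermediate
5 | methyl 3-{[tert-butyl(dimethyl)silyl]oxymethyl}but-3-enoate | C=C(CO[Si](C)(C)C(C)(C)C)CC(=O)OC | intermediate
6 | 3-{[tert-butyl(dimethyl)silyl]oxymethyl}but-3-enoic acid | C=C(CO[Si](C)(C)C(C)(C)C)CC(=O)O | intermediate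
7 | (2E)-3-methylpenta-2,4-dien-1-yl 3-{[tert-butyl(dimethyl)silyl]oxymethyl}but-3-enoate | C=C/C(C)=C/COC(=O)CC(=C)CO[Si](C)(C)C(C)(C)C | intermediate
8 | O-boron ketene acetal of 7, boron held in the (4S,5S)-4,5-diphenyl-1,3-bis{[3,5-bis(trifluoromethyl)phenyl]sulfonyl}-1,3,2-diazaborolidine (enolate geometry not specified) | C=C/C(C)=C/COC(OB1N(S(=O)(=O)c2cc(C(F)(F)F)cc(C(F)(F)F)c2)[C@@H](c2ccccc2)[C@H](c2ccccc2)N1S(=O)(=O)c1cc(C(F)(F)F)cc(C(F)(F)F)c1)=CC(=C)CO[Si](C)(C)C(C)(C)C | intermediate
9 | (2R)-2-[3-(TBSO)prop-1-en-2-yl]-3-ethenyl-3-methylpent-4-enoic acid | C=CC(C)(C=C)[C@H](C(=C)CO[Si](C)(C)C(C)(C)C)C(=O)O | intermediate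
10 | potassium methyl malonate (potassium 3-methoxy-3-oxopropanoate) | COC(=O)CC(=O)[O-].[K+] | starting material
11 | 1-acylimidazole of 9 | C=CC(C)(C=C)[C@H](C(=C)CO[Si](C)(C)C(C)(C)C)C(=O)n1ccnc1 | intermediate
12 | 2-acylmalonic acid monomethyl ester from 11 (C2 of the malonate not specified) | C=CC(C)(C=C)[C@H](C(=C)CO[Si](C)(C)C(C)(C)C)C(=O)C(C(=O)O)C(=O)OC | intermediate
13 | methyl (4R)-4-[3-(TBSO)prop-1-en-2-yl]-5-ethenyl-5-methyl-3-oxohept-6-enoate | C=CC(C)(C=C)[C@H](C(=C)CO[Si](C)(C)C(C)(C)C)C(=O)CC(=O)OC | intermediate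
14 | methyl (3R,4R)-4-[3-(TBSO)prop-1-en-2-yl]-5-ethenyl-3-hydroxy-5-methylhept-6-enoate | C=CC(C)(C=C)[C@H](C(=C)CO[Si](C)(C)C(C)(C)C)[C@H](O)CC(=O)OC | intermediate
15 | tert-butyl bromoacetate | CC(C)(C)OC(=O)CBr | starting material
16 | dilithium alkoxide enolate of 14 | C=CC(C)(C=C)[C@H](C(=C)CO[Si](C)(C)C(C)(C)C)[C@H]([O-])C=C([O-])OC.[Li+].[Li+] | intermediate
17 | 4-tert-butyl 1-methyl (2S)-2-{(1S,2R)-2-[3-(TBSO)prop-1-en-2-yl]-3-ethenyl-1-hydroxy-3-methylpent-4-en-1-yl}butanedioate | C=CC(C)(C=C)[C@H](C(=C)CO[Si](C)(C)C(C)(C)C)[C@H](O)[C@H](CC(=O)OC(C)(C)C)C(=O)OC | intermediate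
18 | 4-tert-butyl 1-methyl (2S)-2-{(1S,2R)-1-(TBSO)-2-[3-(TBSO)prop-1-en-2-yl]-3-ethenyl-3-methylpent-4-en-1-yl}butanedioate | C=CC(C)(C=C)[C@H](C(=C)CO[Si](C)(C)C(C)(C)C)[C@H](O[Si](C)(C)C(C)(C)C)[C@H](CC(=O)OC(C)(C)C)C(=O)OC | intermediate
19 | tert-butyl (3S,4S,5R)-4-(TBSO)-5-[3-(TBSO)prop-1-en-2-yl]-6-ethenyl-3-formyl-6-methyloct-7-enoate | C=CC(C)(C=C)[C@H](C(=C)CO[Si](C)(C)C(C)(C)C)[C@H](O[Si](C)(C)C(C)(C)C)[C@H](CC(=O)OC(C)(C)C)C=O | intermediate
20 | tert-butyl (3R,4R,5R)-4-(TBSO)-5-[3-(TBSO)prop-1-en-2-yl]-3,6-diethenyl-6-methyloct-7-enoate | C=CC(C)(C=C)[C@H](C(=C)CO[Si](C)(C)C(C)(C)C)[C@H](O[Si](C)(C)C(C)(C)C)[C@H](CC(=O)OC(C)(C)C)C=C | intermediate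
21 | tert-butyl 2-{(1R,4R,5R,6R)-6-(TBSO)-5-[3-(TBSO)prop-1-en-2-yl]-4-ethenyl-4-methylcyclohex-2-en-1-yl}acetate | C=C[C@]1(C)C=C[C@@H](CC(=O)OC(C)(C)C)[C@@H](O[Si](C)(C)C(C)(C)C)[C@H]1C(=C)CO[Si](C)(C)C(C)(C)C | intermediate
22 | lithium enolate of 21 | C=C[C@]1(C)C=C[C@@H](C=C([O-])OC(C)(C)C)[C@@H](O[Si](C)(C)C(C)(C)C)[C@H]1C(=C)CO[Si](C)(C)C(C)(C)C.[Li+] | intermediate
23 | tert-butyl 3-(dimethylamino)-2-(ring of 21)propanoate (α-carbon not specified) | C=C[C@]1(C)C=C[C@@H](C(CN(C)C)C(=O)OC(C)(C)C)[C@@H](O[Si](C)(C)C(C)(C)C)[C@H]1C(=C)CO[Si](C)(C)C(C)(C)C | intermediate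
24 | N-methyl quaternary iodide of 23 | C=C[C@]1(C)C=C[C@@H](C(C[N+](C)(C)C)C(=O)OC(C)(C)C)[C@@H](O[Si](C)(C)C(C)(C)C)[C@H]1C(=C)CO[Si](C)(C)C(C)(C)C.[I-] | intermediate
25 | tert-butyl 2-{(1S,4R,5R,6R)-6-(TBSO)-5-[3-(TBSO)prop-1-en-2-yl]-4-ethenyl-4-methylcyclohex-2-en-1-yl}prop-2-enoate | C=C[C@]1(C)C=C[C@@H](C(=C)C(=O)OC(C)(C)C)[C@@H](O[Si](C)(C)C(C)(C)C)[C@H]1C(=C)CO[Si](C)(C)C(C)(C)C | intermediate
26 | tert-butyl 2-{(1S,2S,3S,4S,5R,6R)-4-(TBSO)-3-[3-(TBSO)prop-1-en-2-yl]-2-ethenyl-2-methyl-7-oxabicyclo[4.1.0]heptan-5-yl}prop-2-enoate (epoxide on the α face) | C=C[C@]1(C)[C@@H]2O[C@@H]2[C@@H](C(=C)C(=O)OC(C)(C)C)[C@@H](O[Si](C)(C)C(C)(C)C)[C@H]1C(=C)CO[Si](C)(C)C(C)(C)C | intermediate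
27 | (3aR,4S,5S,6S,7S,7aS)-4-(TBSO)-5-[3-(TBSO)prop-1-en-2-yl]-6-ethenyl-7-hydroxy-6-methyl-3-methylidenehexahydro-1-benzofuran-2(3H)-one | C=C[C@]1(C)[C@H](O)[C@H]2OC(=O)C(=C)[C@H]2[C@@H](O[Si](C)(C)C(C)(C)C)[C@H]1C(=C)CO[Si](C)(C)C(C)(C)C | intermediate
28 | (3aR,4S,5S,6S,7S,7aS)-4-(TBSO)-6-ethenyl-7-hydroxy-5-(3-hydroxyprop-1-en-2-yl)-6-methyl-3-methylidenehexahydro-1-benzofuran-2(3H)-one | C=C[C@]1(C)[C@H](O)[C@H]2OC(=O)C(=C)[C@H]2[C@@H](O[Si](C)(C)C(C)(C)C)[C@H]1C(=C)CO | intermediate
29 | 2-[(3aR,4S,5S,6S,7S,7aS)-7-acetoxy-4-(TBSO)-6-ethenyl-6-methyl-3-methylidene-2-oxooctahydro-1-benzofuran-5-yl]prop-2-en-1-yl acetate | C=C[C@]1(C)[C@H](OC(C)=O)[C@H]2OC(=O)C(=C)[C@H]2[C@@H](O[Si](C)(C)C(C)(C)C)[C@H]1C(=C)COC(C)=O | intermediate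
30 | 2-[(3aS,4S,5S,6S,7S,7aS)-7-acetoxy-6-ethenyl-4-hydroxy-6-methyl-3-methylidene-2-oxooctahydro-1-benzofuran-5-yl]prop-2-en-1-yl acetate | C=C[C@]1(C)[C@H](OC(C)=O)[C@H]2OC(=O)C(=C)[C@H]2[C@@H](O)[C@H]1C(=C)COC(C)=O | intermediate
31 | (3aS,4S,5S,6S,7S,7aS)-7-acetoxy-5-[3-(acetoxy)prop-1-en-2-yl]-6-ethenyl-6-methyl-3-methylidene-2-oxooctahydro-1-benzofuran-4-yl 2-methylpropanoate (CNP0500052.1) | C=C[C@]1(C)[C@H](OC(C)=O)[C@H]2OC(=O)C(=C)[C@H]2[C@@H](OC(=O)C(C)C)[C@H]1C(=C)COC(C)=O | target

## Step count and least certain steps

Total step count: 19. Longest linear sequence: 18 steps (3 → 31, steps 2 to 19); step 1 prepares 2 off the main line.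

**Step 13 (key step).** The most likely failure is weak discrimination between the two diastereotopic vinyl groups. Methyl and vinyl are similar in size, so if the chiral aryloxide is mismatched or only weakly matched with the C5, C6, C7 array, closure onto either vinyl group becomes comparable. Ring closure onto the C3=C4 alkene, or catalyst decomposition by traces of water, could add to this. Fallback: starting from 20, catalyst-controlled group selection is given up. The ring is closed with the achiral complex RuCl2(H2IMes)(=CH-C6H4-2-OiPr) in CH2Cl2 at 40 °C; the C10 epimer F1 that is then expected beside 21 is removed by chromatography, and the route resumes at 21.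

**Step 15.** Poor facial selectivity is the main risk, since the α face is flanked by the C10 vinyl group; competing epoxidation of the propenyl alkene is the second. A β-epoxide cannot be opened by the C12 ester and would be lost. Fallback: starting from 25, iodolactonisation (I2, NaHCO3, MeCN, 0 °C) lets the tether decide. The carboxyl oxygen can only reach the β face of C8, so iodine ends on the α face of C9 whatever the intrinsic face preference, giving the cis-fused 9α-iodo lactone F2 with loss of the tert-butyl group. Exchange of iodine for oxygen through the C9 radical (Bu3SnH, TEMPO in excess, C6H6, 70 °C) should give the alkoxyamine F3, the radical being trapped on the convex α face away from the lactone ring and fast enough to outrun a 1,2-vinyl shift. N–O cleavage with Zn and AcOH comes back to 27, which is desilylated to 28 as in step 16.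

**Step 8.** Facial selectivity of hydride addition may be moderate with a small hydride, because only the C5 centre controls it. Fallback: starting from 13, the reduction is put under reagent control with catecholborane and the antipode of the 2-methyl-oxazaborolidine catalyst that is matched to the 3R alcohol. Any 3-epimer F4 is separated, oxidised back with Dess–Martin periodinane and re-enters at 13; the route resumes at 14.

**Step 6.** Enantioselectivity may be eroded if the boron enolate forms as a mixture of geometries, and the rearrangement of boron enolates is slow. Fallback: starting from 7, an achiral Ireland–Claisen rearrangement (LiN(iPr)2, Me3SiCl, THF, −78 → 23 °C) through the trimethylsilyl ketene acetal F5 and the silyl ester F6 gives the racemic acid (9 with its enantiomer F7). Crystallisation of the 1-phenylethylammonium salt F8 (amine enantiomer as required for the salt of 9 to separate) and acidification come back to 9.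

**Step 7.** C-Acylation by the very hindered acyl imidazolide may stall, and long activation invites epimerisation at C5. Fallback: starting from 9, LiAlH4 reduction gives the primary alcohol F9 and Dess–Martin oxidation the aldehyde F10. SnCl2-catalysed homologation with methyl diazoacetate (Roskamp reaction) comes back to 13.

## Further compounds

F1 | step 13 | C10 epimer of 21: tert-butyl 2-{(1R,4S,5R,6R)-6-(TBSO)-5-[3-(TBSO)prop-1-en-2-yl]-4-ethenyl-4-methylcyclohex-2-en-1-yl}acetate | C=C[C@@]1(C)C=C[C@@H](CC(=O)OC(C)(C)C)[C@@H](O[Si](C)(C)C(C)(C)C)[C@H]1C(=C)CO[Si](C)(C)C(C)(C)C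
F2 | step 15 | 7-iodo analogue of 27 (iodine on C9, α face, trans to the lactone oxygen) | C=C[C@]1(C)[C@H](I)[C@H]2OC(=O)C(=C)[C@H]2[C@@H](O[Si](C)(C)C(C)(C)C)[C@H]1C(=C)CO[Si](C)(C)C(C)(C)C
F3 | step 15 | 2,2,6,6-tetramethylpiperidin-1-yl ether of 27 at the C9 oxygen | C=C[C@]1(C)[C@H](ON3C(C)(C)CCCC3(C)C)[C@H]2OC(=O)C(=C)[C@H]2[C@@H](O[Si](C)(C)C(C)(C)C)[C@H]1C(=C)CO[Si](C)(C)C(C)(C)C
F4 | step 8 | 3-epimer of 14: methyl (3S,4R)-4-[3-(TBSO)prop-1-en-2-yl]-5-ethenyl-3-hydroxy-5-methylhept-6-enoate | C=CC(C)(C=C)[C@H](C(=C)CO[Si](C)(C)C(C)(C)C)[C@@H](O)CC(=O)OC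
F5 | step 6 | trimethylsilyl ketene acetal of 7 | C=C/C(C)=C/COC(O[Si](C)(C)C)=CC(=C)CO[Si](C)(C)C(C)(C)C
F6 | step 6 | racemic trimethylsilyl ester of 2-[3-(TBSO)prop-1-en-2-yl]-3-ethenyl-3-methylpent-4-enoic acid | C=CC(C)(C=C)C(C(=C)CO[Si](C)(C)C(C)(C)C)C(=O)O[Si](C)(C)C
F7 | step 6 | (2S)-2-[3-(TBSO)prop-1-en-2-yl]-3-ethenyl-3-methylpent-4-enoic acid (enantiomer of 9) | C=CC(C)(C=C)[C@@H](C(=C)CO[Si](C)(C)C(C)(C)C)C(=O)O
F8 | step 6 | 1-phenylethylammonium salt of 9 (one diastereomer, hand of the amine not drawn) | C=CC(C)(C=C)[C@H](C(=C)CO[Si](C)(C)C(C)(C)C)C(=O)[O-].CC([NH3+])c1ccccc1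
F9 | step 7 | (2R)-2-[3-(TBSO)prop-1-en-2-yl]-3-ethenyl-3-methylpent-4-en-1-ol | C=CC(C)(C=C)[C@H](C(=C)CO[Si](C)(C)C(C)(C)C)CO
F10 | step 7 | (2R)-2-[3-(TBSO)prop-1-en-2-yl]-3-ethenyl-3-methylpent-4-enal | C=CC(C)(C=C)[C@H](C(=C)CO[Si](C)(C)C(C)(C)C)C=O
A1 | alternative 1 | 4,4-dimethoxy-2-methyl-2-[2-(phenylsulfinyl)ethyl]-3-(prop-1-en-2-yl)cyclohexan-1-one (sulfinylethyl trans to propenyl) | O=S(CC[C@]1(C)C(=O)CCC(OC)(OC)[C@H]1C(C)=C)c1ccccc1
A2 | alternative 1 | 4,4-dimethoxy-2-methylcyclohex-2-en-1-one | CC1=CC(OC)(OC)CCC1=O
A3 | alternative 2 | cis-fused α-methylene lactone with C9 4-methoxybenzyl ether, C6 TBS ether and C15 acetate | C=C[C@]1(C)[C@H](OCc3ccc(OC)cc3)[C@H]2OC(=O)C(=C)[C@H]2[C@@H](O[Si](C)(C)C(C)(C)C)[C@H]1C(=C)COC(C)=O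
A4 | alternative 2 | methyl (2Z,4R,5S,6S,7S)-5-[3-(acetoxy)prop-1-en-2-yl]-2-(bromomethyl)-4-(TBSO)-6-ethenyl-7-[(4-methoxybenzyl)oxy]-6-methyl-8-oxooct-2-enoate | O=C[C@@H](OCc1ccc(OC)cc1)[C@@](C)(C=C)[C@H](C(=C)COC(C)=O)[C@H](O[Si](C)(C)C(C)(C)C)/C=C(\CBr)C(=O)OC
A5 | alternative 3 | methyl 6-acetyl-5-(TBSO)-1-methylcyclohex-3-ene-1-carboxylate (acetyl and silyloxy cis, ester trans to acetyl) | COC(=O)[C@]1(C)CC=C[C@@H](O[Si](C)(C)C(C)(C)C)[C@H]1C(C)=O
A6 | alternative 3 | (1E)-1-(TBSO)buta-1,3-diene | C=C/C=C/O[Si](C)(C)C(C)(C)C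
A7 | alternative 3 | methyl (2E)-2-methyl-4-oxopent-2-enoate | COC(=O)/C(C)=C/C(C)=O
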